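**Retrosynthetic overview**

1. Numbering: C1 = oxirane carbon bearing C7H2OBz, C2/C3 = CHOAc, C4/C5 = CHOH, C6 = oxirane CH. The plan rests on the C5–C6 bond of the cyclohexane ring: in the diol that precedes the oxirane, O5 and O6 are cis and both trans to O4 and O1 (which share one face), the signature of a dialdehyde pinacol cyclisation.
2. Oxirane (second ring, formed after the carbocycle): the C1 alkoxide displaces C6–O of a C5/C6 cyclic sulfate with inversion ⇐ cis-5,6-diol 16; then PMB → OAc at C2/C3, sulfate and benzyl removal.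
3. Cyclohexane (first ring): C5–C6 by SmI2 pinacol coupling of dialdehyde 15 ⇐ double ozonolysis of bis-vinyl acetonide 13.
4. C1 quaternary centre: chelate-controlled addition of a hydroxymethyl anion equivalent (C7) to vinyl ketone 9; C6 from vinylmagnesium bromide.
5. C1–C5 (D-xylo triad at C2–C4, PMB/PMB/Bn pattern, C5 aldehyde latent as a vinyl group) ⇐ zinc fragmentation of 6-iodoglucoside 5, made from methyl 4,6-O-benzylidene-α-D-glucopyranoside 1.

Key step: step 10

Remark: the C1–C5 segment is taken from commercial glucoside 1, whose C2–C4 have the D-xylose configuration, because this gives the 2,3-di-O-PMB/4-O-benzyl pattern and a vinyl precursor of the C5 aldehyde in four steps, so both aldehydes arise in one ozonolysis.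
Convention: ring drawn C1→C6 clockwise; β = towards the viewer, α = away. PMB = 4-methoxybenzyl.

**Route**

Step 1
Reactants: 1 methyl 4,6-O-benzylidene-α-D-glucopyranoside; 2 4-methoxybenzyl chloride
Product: 3 methyl 4,6-O-benzylidene-2,3-di-O-PMB-α-D-glucopyranoside
Conditions: NaH, Bu4NI (cat.), DMF, 0 °C → rt
Reagents that add atoms: 4-methoxybenzyl chloride (2), COc1ccc(CCl)cc1
Why: Williamson etherification of the two secondary alkoxides with the benzylic chloride; the acetal and glycoside are base-stable and no stereocentre is touched.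

Step 2
Reactants: 3 methyl 4,6-O-benzylidene-2,3-di-O-PMB-α-D-glucopyranoside
Product: 4 methyl 4-O-benzyl-2,3-di-O-PMB-α-D-glucopyranoside
Conditions: BH3·THF, Cu(OTf)2 (cat.), THF, rt; MeOH quench
Reagents that add atoms: none
Why: Regioselective reductive opening of the benzylidene acetal: Lewis-acid-activated borane coordinates the less hindered O6, the C–O6 bond breaks and hydride is delivered to the oxocarbenium ion, so the benzyl group should stay on O4 and the primary 6-OH is freed, with the PMB ethers untouched.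

Step 3
Reactants: 4 methyl 4-O-benzyl-2,3-di-O-PMB-α-D-glucopyranoside
Product: 5 methyl 4-O-benzyl-6-deoxy-6-iodo-2,3-di-O-PMB-α-D-glucopyranoside
Conditions: I2, PPh3, imidazole, toluene, 70 °C
Reagents that add atoms: iodine, II
Why: Garegg–Samuelsson (Appel-type) iodination: the primary alkoxyphosphonium ion of the only free hydroxyl is displaced by iodide in an SN2 step.

Step 4
Reactants: 5 methyl 4-O-benzyl-6-deoxy-6-iodo-2,3-di-O-PMB-α-D-glucopyranoside
Product: 6 4-O-benzyl-5,6-dideoxy-2,3-di-O-PMB-D-xylo-hex-5-enose (open-chain aldehyde)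
Conditions: Zn dust (activated), THF/H2O (9:1), ultrasound, 40 °C
Reagents that add atoms: none
Why: Bernet–Vasella reductive fragmentation: zinc inserts into C6–I, β-elimination breaks C5–O5 to form the C5=C6 alkene, and the hemiacetal anion loses methoxide to give the aldehyde, leaving C2–C4 untouched.

Step 5
Reactants: 6 hexenal; 7 vinylmagnesium bromide
Product: 8 C3-epimeric 6-benzyloxy-4,5-bis(PMB-oxy)octa-1,7-dien-3-ols
Conditions: THF, −78 → −20 °C
Reagents that add atoms: vinylmagnesium bromide (7), C=C[Mg]Br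
Why: Grignard 1,2-addition to the aldehyde; both carbinol epimers are acceptable because this centre is oxidised in the next step.

Step 6
Reactants: 8 epimeric dienols
Product: 9 (4R,5S,6R)-6-benzyloxy-4,5-bis(PMB-oxy)octa-1,7-dien-3-one
Conditions: Dess–Martin periodinane, NaHCO3, CH2Cl2, 0 °C → rt
Reagents that add atoms: none
Why: Dess–Martin oxidation of a secondary allylic alcohol under buffered conditions that should not epimerise the α-alkoxy centre.

Step 7
Reactants: 9 vinyl ketone; 10 (chloromethyl)(isopropoxy)dimethylsilane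
Product: 12 tertiary/primary 1,7-diol (C1 carries OH and C7H2OH and vinyl), via β-hydroxysilane 11 (not isolated)
Conditions: 10, Mg, THF, rt (Grignard reagent); 9, MgBr2·OEt2, CH2Cl2, −78 °C; then 30% H2O2, KF, KHCO3, THF/MeOH, rt
Reagents that add atoms: (chloromethyl)(isopropoxy)dimethylsilane (10), CC(C)O[Si](C)(C)CCl; hydrogen peroxide, OO
Why: Cram-chelate-controlled Grignard 1,2-addition followed by Tamao oxidation (nucleophilic hydroxymethylation): magnesium bridges the ketone oxygen and the C2 OPMB oxygen, the silylmethyl group enters from the chelate face carrying the C2 hydrogen, which places O1 and O2 on the same side of the C6–C1–C2–C3 chain (cis on the future ring), and C–Si is then oxidised to C–OH with retention without touching the terminal alkenes.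

Step 8
Reactants: 12 1,7-diol
Product: 13 1,7-O-isopropylidene bis-vinyl compound
Conditions: 2,2-dimethoxypropane, PPTS (cat.), CH2Cl2, rt
Reagents that add atoms: 2,2-dimethoxypropane, COC(C)(C)OC
Why: Acid-catalysed transketalisation closes the five-membered ketal on the primary/tertiary 1,2-diol, masking O1 (which would otherwise form a lactol with the C5 aldehyde) with a group that cannot migrate to a samarium alkoxide.

Step 9
Reactants: 13 bis-vinyl acetonide
Product: 15 branched xylo-dialdehyde (C5 and C6 as CHO), via bis-ozonide 14 (not isolated)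
Conditions: O3, CH2Cl2, −78 °C (Sudan Red 7B end point); PPh3, −78 °C → rt; short silica plug, used at once
Reagents that add atoms: ozone, [O-][O+]=O
Why: Ozonolysis with reductive work-up: the two monosubstituted alkenes react far faster than the anisyl and phenyl rings, the ozonides are reduced by PPh3, C1 is quaternary and cannot epimerise, and C4 is preserved by the neutral cold work-up.

Step 10
Reactants: 15 branched xylo-dialdehyde
Product: 16 cis-5,6-diol cyclitol (spiro 1,7-acetonide; 5β,6β-diol)
Conditions: SmI2 (3 equiv), t-BuOH (3 equiv), THF, −78 → −20 °C, slow addition of 15 at high dilution; sat. aq. NaHCO3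
Reagents that add atoms: none
Why: Single-electron transfer from SmI2 to one aldehyde gives a ketyl bound to trivalent samarium that adds to the second, samarium-activated aldehyde, and a second electron transfer with protonation delivers the diolate; this is the known SmI2 pinacol cyclisation of carbohydrate-derived 1,6-dialdehydes to cis-cyclohexane-1,2-diols. The cyclohexane ring is closed by 6-exo-trig attack of one ketyl carbon on the other carbonyl carbon, forming the C5–C6 bond. The cis relation of the new C5 and C6 hydroxyls follows from both oxygens being bridged by samarium in the cyclic transition state. Their facial sense is set by the flanking C4–OBn and C1–O(ketal) bonds: each O–Sm bond turns away from the neighbouring C–O bond (dipole and steric repulsion), and since both neighbours lie on the α face the preferences reinforce, giving the chair with the C2–C5 oxygens equatorial and the C6 hydroxyl axial and anti-periplanar to the axial C1–O bond, whereas the other cis isomer would put O5 in a 1,3-diaxial clash with O1. The step needs ring closure to outrun simple reduction, intermolecular coupling and β-alkoxide loss from the ketyl; high dilution, excess SmI2 without HMPA and t-BuOH as the only proton source should secure this.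

Step 11
Reactants: 16 cis-5,6-diol
Product: 17 5,6-cyclic sulfate
Conditions: NaH, DMF/THF, −30 °C; 1,1'-sulfonyldiimidazole, −30 → 0 °C
Reagents that add atoms: 1,1'-sulfonyldiimidazole, O=S(=O)(n1ccnc1)n1ccnc1
Why: Cyclic sulfate formation by sulfuryl transfer: the dialkoxide attacks sulfonyldiimidazole once intermolecularly and once intramolecularly, closing the cis-fused five-membered ring without a RuO4 oxidation that would endanger the PMB ethers.

Step 12
Reactants: 17 cyclic sulfate acetonide
Product: 18 1,7-diol 5,6-cyclic sulfate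
Conditions: CSA (cat.), MeOH/CH2Cl2, 0 °C → rt
Reagents that add atoms: none
Why: Acid-catalysed transketalisation to methanol removes the isopropylidene group; the benzylic ethers tolerate catalytic sulfonic acid and the hindered secondary cyclic sulfate should not be opened by a neutral alcohol at room temperature.

Step 13
Reactants: 18 1,7-diol cyclic sulfate
Product: 19 7-O-benzoate with free tertiary 1-OH
Conditions: BzCl, 2,4,6-collidine, CH2Cl2, −20 → 0 °C
Reagents that add atoms: benzoyl chloride, O=C(Cl)c1ccccc1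
Why: Selective acylation of the primary C7 hydroxyl beside the unreactive tertiary C1 hydroxyl, with a hindered base that does not open the cyclic sulfate.

Step 14
Reactants: 19 7-O-benzoate cyclic sulfate
Product: 21 tetrabutylammonium 1,6α-oxirane 5-O-sulfate, via sodium sulfate 20 (not isolated)
Conditions: NaH, THF, 0 °C → rt; then aq. Bu4NHSO4, CH2Cl2 extraction
Reagents that add atoms: tetrabutylammonium hydrogen sulfate, CCCC[N+](CCCC)(CCCC)CCCC.OS(=O)(=O)[O-]
Why: Intramolecular SN2 opening of the cyclic sulfate by the neighbouring alkoxide (3-exo-tet oxirane formation from a β-hydroxy cyclic sulfate): the axial C1 alkoxide is anti-periplanar to the axial C6–O bond and attacks C6 with inversion, so the oxirane lies on the α face, O5 remains as a sulfate monoester, and cation exchange makes the salt extractable.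

Step 15
Reactants: 21 oxirane sulfate salt
Product: 22 2,3-diol
Conditions: DDQ, CH2Cl2/pH 7 buffer, 0 °C → rt
Reagents that add atoms: none
Why: Oxidative cleavage of both PMB ethers by DDQ (benzylic hydride abstraction, hydrolysis of the oxocarbenium ion), which should leave the benzyl ether, benzoate, oxirane and sulfate untouched.

Step 16
Reactants: 22 2,3-diol
Product: 23 2,3-diacetate
Conditions: Ac2O, pyridine, DMAP (cat.), CH2Cl2, 0 °C → rt
Reagents that add atoms: acetic anhydride, CC(=O)OC(C)=O
Why: DMAP-catalysed acetylation of the two free secondary alcohols while O5 is masked as sulfate and O4 as benzyl ether; Payne rearrangement is excluded because O2 is cis to the oxirane oxygen.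

Step 17
Reactants: 23 diacetate sulfate salt
Product: 24 4-O-benzyl ether of the target (free 5-OH)
Conditions: H2SO4 (cat.), H2O (2 equiv), THF, rt
Reagents that add atoms: none
Why: Acid-catalysed hydrolysis of a secondary alkyl sulfate monoester with catalytic acid and stoichiometric water, which cleaves S–O with retention at C5 under conditions mild enough for the acetates and the electron-poor oxirane; with O4 still benzylated no acetyl group can migrate.

Step 18
Reactants: 24 4-O-benzyl ether
Product: 25 target, [(1S,2R,3S,4R,5R,6S)-2,3-diacetoxy-4,5-dihydroxy-7-oxabicyclo[4.1.0]heptan-1-yl]methyl benzoate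
Conditions: H2 (1 atm), Pd/C, EtOAc, rt
Reagents that add atoms: none
Why: Hydrogenolysis of the benzyl ether on palladium under neutral conditions, which should not touch the non-benzylic oxirane or the esters nor cause acyl migration.

**Compound list**

1 | methyl 4,6-O-benzylidene-α-D-glucopyranoside (R acetal) | CO[C@@H]1[C@H](O)[C@@H](O)[C@@H]2O[C@H](c3ccccc3)OC[C@H]2O1 | starting material
2 | 4-methoxybenzyl chloride | COc1ccc(CCl)cc1 | starting material
3 | methyl 4,6-O-benzylidene-2,3-di-O-(4-methoxybenzyl)-α-D-glucopyranoside | CO[C@@H]1[C@H](OCc3ccc(OC)cc3)[C@@H](OCc3ccc(OC)cc3)[C@@H]2O[C@H](c3ccccc3)OC[C@H]2O1 | intermediate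
4 | methyl 4-O-benzyl-2,3-di-O-(4-methoxybenzyl)-α-D-glucopyranoside | CO[C@@H]1[C@H](OCc2ccc(OC)cc2)[C@@H](OCc2ccc(OC)cc2)[C@H](OCc2ccccc2)[C@@H](CO)O1 | intermediate
5 | methyl 4-O-benzyl-6-deoxy-6-iodo-2,3-di-O-(4-methoxybenzyl)-α-D-glucopyranoside | CO[C@@H]1[C@H](OCc2ccc(OC)cc2)[C@@H](OCc2ccc(OC)cc2)[C@H](OCc2ccccc2)[C@@H](CI)O1 | intermediate
6 | (2R,3S,4R)-4-(benzyloxy)-2,3-bis[(4-methoxybenzyl)oxy]hex-5-enal | O=C[C@H](OCc1ccc(OC)cc1)[C@@H](OCc1ccc(OC)cc1)[C@H](OCc1ccccc1)C=C | intermediate
7 | vinylmagnesium bromide | C=C[Mg]Br | starting material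
8 | (3RS,4S,5S,6R)-6-(benzyloxy)-4,5-bis[(4-methoxybenzyl)oxy]octa-1,7-dien-3-ol (both C3 epimers) | C=CC(O)[C@H](OCc1ccc(OC)cc1)[C@@H](OCc1ccc(OC)cc1)[C@H](OCc1ccccc1)C=C | intermediate
9 | (4R,5S,6R)-6-(benzyloxy)-4,5-bis[(4-methoxybenzyl)oxy]octa-1,7-dien-3-one | C=CC(=O)[C@H](OCc1ccc(OC)cc1)[C@@H](OCc1ccc(OC)cc1)[C@H](OCc1ccccc1)C=C | intermediate
10 | (chloromethyl)(isopropoxy)dimethylsilane | CC(C)O[Si](C)(C)CCl | starting material
11 | (3S,4R,5S,6R)-6-(benzyloxy)-3-{[isopropoxy(dimethyl)silyl]methyl}-4,5-bis[(4-methoxybenzyl)oxy]octa-1,7-dien-3-ol | C=C[C@@](O)(C[Si](C)(C)OC(C)C)[C@H](OCc1ccc(OC)cc1)[C@@H](OCc1ccc(OC)cc1)[C@H](OCc1ccccc1)C=C | intermediate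
12 | (3R,4R,5S,6R)-6-(benzyloxy)-3-(hydroxymethyl)-4,5-bis[(4-methoxybenzyl)oxy]octa-1,7-dien-3-ol | C=C[C@@](O)(CO)[C@H](OCc1ccc(OC)cc1)[C@@H](OCc1ccc(OC)cc1)[C@H](OCc1ccccc1)C=C | intermediate
13 | 1,7-O-isopropylidene ketal of 12 (4-vinyl-2,2-dimethyl-1,3-dioxolane carrying the C2–C5 chain at its C4) | C=C[C@@]1(COC(C)(C)O1)[C@H](OCc2ccc(OC)cc2)[C@@H](OCc2ccc(OC)cc2)[C@H](OCc2ccccc2)C=C | intermediate
14 | bis(1,2,4-trioxolane) of 13 (both vinyl groups as ozonides, ozonide carbons as epimer mixtures) | O1OC(OC1)[C@@]2(COC(C)(C)O2)[C@H](OCc3ccc(OC)cc3)[C@@H](OCc3ccc(OC)cc3)[C@H](OCc3ccccc3)C4OCOO4 | intermediate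
15 | branched xylo-dialdehyde: C6HO–C1(O1,C7H2O7 as acetonide)–C2H(OPMB)–C3H(OPMB)–C4H(OBn)–C5HO | O=C[C@@]1(COC(C)(C)O1)[C@H](OCc2ccc(OC)cc2)[C@@H](OCc2ccc(OC)cc2)[C@H](OCc2ccccc2)C=O | intermediate
16 | cis-5,6-diol cyclitol: spiro 1,7-O-isopropylidene (O1 α, C7 β), 2α-OPMB, 3β-OPMB, 4α-OBn, 5β-OH, 6β-OH | CC1(C)OC[C@@]2(O1)[C@H](OCc3ccc(OC)cc3)[C@@H](OCc3ccc(OC)cc3)[C@H](OCc3ccccc3)[C@@H](O)[C@H]2O | intermediate
17 | 5,6-cyclic sulfate of 16 | CC1(C)OC[C@@]2(O1)[C@H](OCc4ccc(OC)cc4)[C@@H](OCc4ccc(OC)cc4)[C@H](OCc4ccccc4)[C@H]3OS(=O)(=O)O[C@@H]23 | intermediate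
18 | 1,7-diol 5,6-cyclic sulfate (acetonide removed) | OC[C@@]1(O)[C@H](OCc3ccc(OC)cc3)[C@@H](OCc3ccc(OC)cc3)[C@H](OCc3ccccc3)[C@H]2OS(=O)(=O)O[C@@H]12 | intermediate
19 | 7-O-benzoate of 18 (free tertiary 1α-OH) | O=C(OC[C@@]1(O)[C@H](OCc3ccc(OC)cc3)[C@@H](OCc3ccc(OC)cc3)[C@H](OCc3ccccc3)[C@H]2OS(=O)(=O)O[C@@H]12)c1ccccc1 | intermediate
20 | sodium salt of the 1,6α-oxirane 5β-O-sulfate (2α,3β-di-OPMB, 4α-OBn, 7-OBz) | O=C(OC[C@]12O[C@H]1[C@H](OS(=O)(=O)[O-])[C@@H](OCc3ccccc3)[C@H](OCc3ccc(OC)cc3)[C@H]2OCc3ccc(OC)cc3)c1ccccc1.[Na+] | intermediate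
21 | tetrabutylammonium salt of the same oxirane 5-O-sulfate | O=C(OC[C@]12O[C@H]1[C@H](OS(=O)(=O)[O-])[C@@H](OCc3ccccc3)[C@H](OCc3ccc(OC)cc3)[C@H]2OCc3ccc(OC)cc3)c1ccccc1.CCCC[N+](CCCC)(CCCC)CCCC | intermediate
22 | 2α,3β-diol (PMB groups removed), tetrabutylammonium 5-O-sulfate | O=C(OC[C@]12O[C@H]1[C@H](OS(=O)(=O)[O-])[C@@H](OCc3ccccc3)[C@H](O)[C@H]2O)c1ccccc1.CCCC[N+](CCCC)(CCCC)CCCC | intermediate
23 | 2α,3β-diacetate, tetrabutylammonium 5-O-sulfate | O=C(OC[C@]12O[C@H]1[C@H](OS(=O)(=O)[O-])[C@@H](OCc3ccccc3)[C@H](OC(C)=O)[C@H]2OC(C)=O)c1ccccc1.CCCC[N+](CCCC)(CCCC)CCCC | intermediate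
24 | [(1S,2R,3S,4R,5R,6S)-2,3-diacetoxy-4-(benzyloxy)-5-hydroxy-7-oxabicyclo[4.1.0]heptan-1-yl]methyl benzoate | O=C(OC[C@]12O[C@H]1[C@H](O)[C@@H](OCc3ccccc3)[C@H](OC(C)=O)[C@H]2OC(C)=O)c1ccccc1 | intermediate
25 | [(1S,2R,3S,4R,5R,6S)-2,3-diacetoxy-4,5-dihydroxy-7-oxabicyclo[4.1.0]heptan-1-yl]methyl benzoate | CC(=O)O[C@H]1[C@H](O)[C@@H](O)[C@@H]2O[C@]2(COC(=O)c2ccccc2)[C@@H]1OC(C)=O | target

**Step count and risks**

Total steps: 18. Longest linear sequence: 18 steps (from 1 to 25).

Steps most likely to fail: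

1. Step 10. The diastereoselectivity at C5/C6 may erode (trans-diol or the other cis-diol), or the ketyls may be reduced or lose a β-alkoxide before ring closure. Fallback, setting out from 13: ring-closing metathesis with the second-generation Grubbs catalyst, RuCl2(=CHPh)(PCy3)(SIMes), in CH2Cl2 at 40 °C should give the spiro-ketal cyclohexene F1 with the C5=C6 double bond. Dihydroxylation with OsO4 (cat.) and N-methylmorpholine N-oxide in acetone/H2O should then take place on the β face, anti to the allylic C4–OBn and C1–O bonds, and the route is rejoined at 16.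

2. Step 7. Conjugate addition to, or polymerisation of, the vinyl ketone may compete with 1,2-addition, and chelate control may be incomplete. Fallback, setting out from 6: lithium (trimethylsilyl)acetylide in THF at −78 °C should give the silylated propargylic alcohols F2, and Dess–Martin oxidation the ynone F3, whose β-carbon is shielded by the silyl group. The Grignard reagent from 10 with MgBr2·OEt2 should add 1,2 to the chelated ynone to give the bis-silyl carbinol F4, which is not isolated. KF/KHCO3/H2O2 should oxidise its C–Si bond and remove the alkynyl silyl group to give the ethynyl diol F5. Semi-hydrogenation (H2, Pd/CaCO3 poisoned with Pb(OAc)2, quinoline, EtOAc) returns to the route at 12.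

3. Step 12. The cyclic sulfate may be opened by solvolysis, or close and re-open at C6 under acid, while the ketal is being cleaved. Fallback, setting out from 16: the acetonide is removed first (AcOH/H2O 4:1, 45 °C) to give the tetraol F6, and the primary C7 hydroxyl is benzoylated selectively (BzCl, 2,4,6-collidine, CH2Cl2, −40 °C) to give the 7-O-benzoate triol F7. SOCl2/Et3N in CH2Cl2 at 0 °C should bridge only the cis-5,6-diol (the 1-OH is trans-diaxial to O6) to give the cyclic sulfite F8, which is oxidised without isolation with RuCl3 (cat.)/NaIO4 at 0 °C with short contact, rejoining the route at 19.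

Further compounds
F1 | step 10 | spiro 1,7-O-isopropylidene cyclohex-5-ene (2α,3β-di-OPMB, 4α-OBn) | CC1(C)OC[C@@]2(O1)[C@H](OCc3ccc(OC)cc3)[C@@H](OCc3ccc(OC)cc3)[C@H](OCc3ccccc3)C=C2
F2 | step 7 | C3-epimeric 6-benzyloxy-4,5-bis(PMB-oxy)-1-(trimethylsilyl)oct-7-en-1-yn-3-ols | C[Si](C)(C)C#CC(O)[C@H](OCc1ccc(OC)cc1)[C@@H](OCc1ccc(OC)cc1)[C@H](OCc1ccccc1)C=C
F3 | step 7 | 6-benzyloxy-4,5-bis(PMB-oxy)-1-(trimethylsilyl)oct-7-en-1-yn-3-one | C[Si](C)(C)C#CC(=O)[C@H](OCc1ccc(OC)cc1)[C@@H](OCc1ccc(OC)cc1)[C@H](OCc1ccccc1)C=C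
F4 | step 7 | tertiary carbinol carrying CH2SiMe2(OiPr) and C≡C–SiMe3 at C1 | C[Si](C)(C)C#C[C@@](O)(C[Si](C)(C)OC(C)C)[C@H](OCc1ccc(OC)cc1)[C@@H](OCc1ccc(OC)cc1)[C@H](OCc1ccccc1)C=C
F5 | step 7 | ethynyl analogue of diol 12 | C#C[C@@](O)(CO)[C@H](OCc1ccc(OC)cc1)[C@@H](OCc1ccc(OC)cc1)[C@H](OCc1ccccc1)C=C
F6 | step 12 | 1,5,6,7-tetraol (2α,3β-di-OPMB, 4α-OBn) | OC[C@@]1(O)[C@H](OCc2ccc(OC)cc2)[C@@H](OCc2ccc(OC)cc2)[C@H](OCc2ccccc2)[C@@H](O)[C@H]1O
F7 | step 12 | 7-O-benzoate 1,5,6-triol | O=C(OC[C@@]1(O)[C@H](OCc2ccc(OC)cc2)[C@@H](OCc2ccc(OC)cc2)[C@H](OCc2ccccc2)[C@@H](O)[C@H]1O)c1ccccc1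
F8 | step 12 | 5,6-cyclic sulfite of F7 (sulfur epimers) | O=C(OC[C@@]1(O)[C@H](OCc3ccc(OC)cc3)[C@@H](OCc3ccc(OC)cc3)[C@H](OCc3ccccc3)[C@H]2OS(=O)O[C@@H]12)c1ccccc1
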